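The dihydropyran ring is disconnected at C3–C4. C4 is a benzylic carbon on C4a, ortho to the ring oxygen O1 on C8a of the phloroglucinol ring, so the precursor is a salicylaldehyde whose formyl carbon is C4. Annulation with 2-methyl-1-nitropropene does the rest in one operation: reversible oxa-Michael addition of the phenol builds O1–C2 with the gem-dimethyl carbon, and the nitronate carbon C3 then closes the pyran ring by an intramolecular Henry reaction on the aldehyde, dehydration giving a 3-nitro-2H-chromene. The nitro group is a masked C3 ketone; after C8 acylation it is unveiled and reduced enantioselectively to the (S)-carbinol.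

Key step: step 2

Remark: 2-methyl-1-nitroprop-1-ene (4) is taken as purchased (otherwise one step from acetone and nitromethane); aldehyde 3 is also sold, in which case step 1 drops out.

Step 1
Reactants: 1 2,4,6-trihydroxytoluene
Product: 3 2,4,6-trihydroxy-3-methylbenzaldehyde, via iminium chloride 2 (not isolated)
Conditions: POCl3 (1.1 equiv), DMF (1.2 equiv), EtOAc, 0 °C to rt; then H2O, 60 °C
Reagents that add atoms: N,N-dimethylformamide, CN(C)C=O; water, O
Why: Vilsmeier–Haack formylation of a phloroglucinol: the two unsubstituted ring carbons of 1 are equivalent by symmetry and the iminium group of 2 deactivates the ring, so a single aldehyde is expected.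

Step 2
Reactants: 3 2,4,6-trihydroxy-3-methylbenzaldehyde; 4 2-methyl-1-nitroprop-1-ene
Product: 7 2,2,6-trimethyl-3-nitro-2H-chromene-5,7-diol, via oxa-Michael adduct 5 (not isolated), via nitro-aldol adduct 6 (not isolated)
Conditions: 4 (3 equiv), DABCO (0.5 equiv), MeCN (concentrated), 50 °C
Reagents that add atoms: 2-methyl-1-nitroprop-1-ene (4), CC(C)=C[N+](=O)[O-]
Why: The phenoxide of 3 adds reversibly to the nitroalkene (oxa-Michael) to give the tertiary ether and a nitronate at C3, which attacks the neighbouring formyl carbon C4 (Henry reaction) and then loses water by E1cB to the push-pull nitroalkene 7, the only irreversible event. The closest known reaction type is the amine-mediated tandem oxa-Michael/Henry synthesis of 3-nitro-2H-chromenes from salicylaldehydes and nitroalkenes, applied here with a β,β-disubstituted nitroalkene. The one ring closed is the pyran ring, by 6-exo-trig attack of the nitronate carbon on the aldehyde C=O (bond C3–C4). The stereocentres C3 and C4 of 6 arise without control and are erased by the dehydration, so no lasting stereocentre is set here. The step needs site selectivity between the two hydroxyls ortho to the aldehyde (the para hydroxyl can add but cannot ring-close): the hydroxyl beside the C-methyl group is flanked on both sides, so its congested tertiary ether should form more slowly and revert faster, and the flux should pass through the hydroxyl next to the unsubstituted ring CH, which becomes O1 and leaves C8 free.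

Step 3
Reactants: 7 2,2,6-trimethyl-3-nitro-2H-chromene-5,7-diol; 8 3-phenylpropanoyl chloride
Product: 9 1-(5,7-dihydroxy-2,2,6-trimethyl-3-nitro-2H-chromen-8-yl)-3-phenylpropan-1-one
Conditions: 8 (1.2 equiv), AlCl3 (4 equiv), PhNO2/CH2Cl2, 0 to 45 °C; ice/aq HCl
Reagents that add atoms: 3-phenylpropanoyl chloride (8), O=C(Cl)CCc1ccccc1
Why: Friedel–Crafts acylation, direct or by O-acylation and Fries shift under the same Lewis acid; C8 is the only unsubstituted ring carbon and lies between O1 and the C7 hydroxyl, so the position of the acyl group is fixed by constitution.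

Step 4
Reactants: 9 1-(5,7-dihydroxy-2,2,6-trimethyl-3-nitro-2H-chromen-8-yl)-3-phenylpropan-1-one
Product: 11 5,7-dihydroxy-2,2,6-trimethyl-8-(3-phenylpropanoyl)-2H-chromen-3(4H)-one, via enamine 10 (not isolated)
Conditions: Fe powder (6 equiv), AcOH/H2O 9:1, 75 °C, under N2
Reagents that add atoms: water, O
Why: Reduction of a conjugated nitroalkene by iron in acetic acid to the enamine and hydrolysis of its imine tautomer (the classical nitroalkene-to-ketone conversion); the chelated aryl ketone is inert to this reductant and the gem-dimethyl group at C2 leaves only one enolization direction.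

Step 5
Reactants: 11 5,7-dihydroxy-2,2,6-trimethyl-8-(3-phenylpropanoyl)-2H-chromen-3(4H)-one
Product: 12 1-[(3S)-3,5,7-trihydroxy-2,2,6-trimethyl-3,4-dihydro-2H-chromen-8-yl]-3-phenylpropan-1-one (target)
Conditions: (R)-2-methyl-CBS-oxazaborolidine (0.3 equiv), BH3·SMe2 (3.5 equiv), THF, −20 °C, slow addition of 11; MeOH, then 1 M HCl
Reagents that add atoms: none
Why: Corey–Bakshi–Shibata reduction: in the catalyst–borane–ketone complex the quaternary C2 side is the large group and the C4 methylene the small one, so the (R)-catalyst should deliver hydride to the face that gives the (S)-alcohol (mirror image of the sense known for tert-alkyl methyl ketones with the (S)-catalyst), which sets C3 by catalyst control, while the chelated, doubly ortho-substituted, electron-rich aryl ketone should react far more slowly.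

Compound list
1 | 2,4,6-trihydroxytoluene (2-methylbenzene-1,3,5-triol) | Cc1c(O)cc(O)cc1O | starting material
2 | [(2,4,6-trihydroxy-3-methylphenyl)methylidene]dimethylammonium chloride (iminium chloride, formed in the flask) | Cc1c(O)c(C=[N+](C)C)c(O)cc1O.[Cl-] | intermediate
3 | 2,4,6-trihydroxy-3-methylbenzaldehyde | Cc1c(O)c(C=O)c(O)cc1O | intermediate
4 | 2-methyl-1-nitroprop-1-ene | CC(C)=C[N+](=O)[O-] | starting material
5 | 2,4-dihydroxy-3-methyl-6-[(2-methyl-1-nitropropan-2-yl)oxy]benzaldehyde (oxa-Michael adduct, formed in the flask) | Cc1c(O)c(C=O)c(OC(C)(C)C[N+](=O)[O-])cc1O | intermediate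
6 | 2,2,6-trimethyl-3-nitrochromane-4,5,7-triol (nitro-aldol adduct, mixture of diastereomers, formed in the flask) | Cc1c(O)c2c(cc1O)OC(C)(C)C([N+](=O)[O-])C2O | intermediate
7 | 2,2,6-trimethyl-3-nitro-2H-chromene-5,7-diol | Cc1c(O)c2c(cc1O)OC(C)(C)C([N+](=O)[O-])=C2 | intermediate
8 | 3-phenylpropanoyl chloride | O=C(Cl)CCc1ccccc1 | starting material
9 | 1-(5,7-dihydroxy-2,2,6-trimethyl-3-nitro-2H-chromen-8-yl)-3-phenylpropan-1-one | Cc1c(O)c2c(c(C(=O)CCc3ccccc3)c1O)OC(C)(C)C([N+](=O)[O-])=C2 | intermediate
10 | 1-(3-amino-5,7-dihydroxy-2,2,6-trimethyl-2H-chromen-8-yl)-3-phenylpropan-1-one (enamine, formed in the flask) | Cc1c(O)c2c(c(C(=O)CCc3ccccc3)c1O)OC(C)(C)C(N)=C2 | intermediate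
11 | 5,7-dihydroxy-2,2,6-trimethyl-8-(3-phenylpropanoyl)-2H-chromen-3(4H)-one | Cc1c(O)c2c(c(C(=O)CCc3ccccc3)c1O)OC(C)(C)C(=O)C2 | intermediate
12 | 1-[(3S)-3,5,7-trihydroxy-2,2,6-trimethyl-3,4-dihydro-2H-chromen-8-yl]-3-phenylpropan-1-one | Cc1c(O)c2c(c(C(=O)CCc3ccccc3)c1O)OC(C)(C)[C@@H](O)C2 | target

Total step count: 5. Longest linear sequence: 5 steps (1 → 3 → 7 → 9 → 11 → 12).

Steps most likely to fail

Step 2. The oxa-Michael addition may revert faster than the nitronate closes onto the electron-rich aldehyde. Addition through the hydroxyl beside the C-methyl group, or C-alkylation of the free ring carbon, would erode the outcome further. The fallback sets out from compound 1 and comes back at compound 9, so it also passes by step 3. Friedel–Crafts acylation of 1 with 8 (AlCl3, PhNO2) gives 1-(2,4,6-trihydroxy-3-methylphenyl)-3-phenylpropan-1-one F1. Its most acidic hydroxyl, para to the ketone, is capped with MOMCl and i-Pr2NEt to give 1-[2,6-dihydroxy-4-(methoxymethoxy)-3-methylphenyl]-3-phenylpropan-1-one F2. Magnesium-mediated ortho-formylation (MgCl2, Et3N, paraformaldehyde, MeCN, reflux) at the only free ring carbon gives 2,4-dihydroxy-6-(methoxymethoxy)-5-methyl-3-(3-phenylpropanoyl)benzaldehyde F3, in which a single hydroxyl is ortho to the formyl group and no ring CH is left. The same DABCO annulation with 4 then gives 1-[7-hydroxy-5-(methoxymethoxy)-2,2,6-trimethyl-3-nitro-2H-chromen-8-yl]-3-phenylpropan-1-one F4, and HCl in MeOH removes the MOM group to give 9.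

Step 3. The Lewis acid may be tied up by the nitro group and the phenoxides, and the push-pull ring may be too deactivated. The result would be O-acylation without Fries shift, or opening of the nitrochromene. The fallback sets out from compound 7 and comes back at compound 12, with the acyl group introduced last on a fully activated ring. Iron in acetic acid converts 7 into 5,7-dihydroxy-2,2,6-trimethyl-2H-chromen-3(4H)-one F5. Corey–Bakshi–Shibata reduction with the (R)-catalyst gives (3S)-2,2,6-trimethylchromane-3,5,7-triol F6. Houben–Hoesch reaction with 3-phenylpropanenitrile (ZnCl2, HCl, Et2O, 0 °C) at the only free ring carbon gives 1-[(3S)-3,5,7-trihydroxy-2,2,6-trimethylchroman-8-yl]-3-phenylpropan-1-iminium chloride F7, which is hydrolysed in warm water to 12.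

Step 5. The aryloxyboranes formed from the two free phenols may reduce the ketone without catalyst control, giving poor facial selectivity. Intramolecular hydride delivery from the C7 aryloxyborane may also over-reduce the aryl ketone. The fallback sets out from compound 11 and comes back at compound 12. It replaces the borane reagent with an (S)-selective ketoreductase chosen from a commercial panel (NADP+, glucose and glucose dehydrogenase for cofactor recycling, pH 7 phosphate buffer with DMSO, 30 °C). This works on the free phenol in water and does not accept the hindered aryl ketone; no further compound arises (none, F0).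

Further compounds
F1 | step 2 | 1-(2,4,6-trihydroxy-3-methylphenyl)-3-phenylpropan-1-one | Cc1c(O)cc(O)c(C(=O)CCc2ccccc2)c1O
F2 | step 2 | 1-[2,6-dihydroxy-4-(methoxymethoxy)-3-methylphenyl]-3-phenylpropan-1-one | Cc1c(OCOC)cc(O)c(C(=O)CCc2ccccc2)c1O
F3 | step 2 | 2,4-dihydroxy-6-(methoxymethoxy)-5-methyl-3-(3-phenylpropanoyl)benzaldehyde | Cc1c(OCOC)c(C=O)c(O)c(C(=O)CCc2ccccc2)c1O
F4 | step 2 | 1-[7-hydroxy-5-(methoxymethoxy)-2,2,6-trimethyl-3-nitro-2H-chromen-8-yl]-3-phenylpropan-1-one | Cc1c(OCOC)c2c(c(C(=O)CCc3ccccc3)c1O)OC(C)(C)C([N+](=O)[O-])=C2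
F5 | step 3 | 5,7-dihydroxy-2,2,6-trimethyl-2H-chromen-3(4H)-one | Cc1c(O)c2c(cc1O)OC(C)(C)C(=O)C2
F6 | step 3 | (3S)-2,2,6-trimethylchromane-3,5,7-triol | Cc1c(O)c2c(cc1O)OC(C)(C)[C@@H](O)C2
F7 | step 3 | 1-[(3S)-3,5,7-trihydroxy-2,2,6-trimethylchroman-8-yl]-3-phenylpropan-1-iminium chloride | Cc1c(O)c2c(c(C(=[NH2+])CCc3ccccc3)c1O)OC(C)(C)[C@@H](O)C2.[Cl-]
F0 | step 5 | none | none
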